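**Retrosynthetic overview**

1. Target 21 is the (3S,4R)-lactone with the two arylmethyl groups cis. It comes from lactone 19 by desilylation and hydrogenolysis. The butyrolactone is the only ring made and is closed late, from the γ-hydroxy acid obtained by ozonolysis/reduction of the propenyl group of acid 16.
2. The plan rests on lactone C3 (ring atoms O1, C2 carbonyl, C3, C4, C5). C3 is a glycolate carbon bonded to oxygen, the C2 carboxyl, a benzylic CH2 and C4, so it maps onto the ketone carbon of a silyl glyoxylate that links two carbon fragments.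
3. Acid 16 comes from a one-flask union of allylic silyl glyoxylate 8 and benzylic Grignard 11: addition (C3–CH2Ar bond), [1,2]-Brook shift, O-silylation, chair Ireland–Claisen [3,3] shift (C3–C4 bond, both stereocentres).
4. Glyoxylate 8 comes from allylic alcohol 4 (diazoacetylation, C-silylation, dioxirane oxidation), and 4 from cross-metathesis of O-benzyleugenol 2 with (S)-but-3-en-2-ol 3. Grignard 11 comes from chloride 10, made from alcohol 9.

Key step: step 8

Remark: the Brook shift is assumed to deliver the glycolate enolate with the silyloxy group cis to the enolate oxygen (magnesium bridging both oxygens in the adduct); the configuration assigned to 16 depends on this. Compounds 1, 3 and 9 are taken as purchased.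

**Step 1**
Reactants: 1 eugenol
Product: 2 4-allyl-1-(benzyloxy)-2-methoxybenzene (O-benzyleugenol)
Conditions: BnBr, K2CO3, acetone, reflux
Reagents that add atoms: benzyl bromide, BrCc1ccccc1
Why: Williamson etherification of the phenoxide with benzyl bromide; the allyl group is inert and no stereocentre is involved.

**Step 2**
Reactants: 2 O-benzyleugenol; 3 (S)-but-3-en-2-ol
Product: 4 (2S,3E)-5-[4-(benzyloxy)-3-methoxyphenyl]pent-3-en-2-ol
Conditions: second-generation Grubbs catalyst RuCl2(=CHPh)(PCy3)(H2IMes) (3 mol%), 1,4-benzoquinone (10 mol%), 2 (2.5 equiv), CH2Cl2, 40 °C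
Reagents that add atoms: none
Why: Olefin cross-metathesis between the readily homodimerising allylarene (in excess) and the slowly homodimerising secondary allylic alcohol should give the E alkene under thermodynamic control, benzoquinone holding back ruthenium-hydride migration of the double bond; the carbinol stereocentre of 3 is not involved and is carried through.

**Step 3**
Reactants: 4 (2S,3E)-5-[4-(benzyloxy)-3-methoxyphenyl]pent-3-en-2-ol
Product: 6 (2S,3E)-5-[4-(benzyloxy)-3-methoxyphenyl]pent-3-en-2-yl 2-diazoacetate, via tosylhydrazone ester 5 (not isolated)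
Conditions: TsNHN=CHCOCl, PhNMe2, CH2Cl2, 0 °C; then Et3N, 0 °C → rt
Reagents that add atoms: glyoxylic acid chloride p-toluenesulfonylhydrazone, Cc1ccc(cc1)S(=O)(=O)NN=CC(Cl)=O
Why: Acylation of the alcohol followed by triethylamine-induced loss of p-toluenesulfinate from the tosylhydrazone (Corey–Myers diazoacetylation, a Bamford–Stevens-type fragmentation) gives the diazoacetate without touching the carbinol C–O bond, so the S configuration is retained.

**Step 4**
Reactants: 6 the diazoacetate
Product: 7 (2S,3E)-5-[4-(benzyloxy)-3-methoxyphenyl]pent-3-en-2-yl 2-(tert-butyldimethylsilyl)-2-diazoacetate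
Conditions: TBSOTf, iPr2NEt, Et2O, −78 °C → rt
Reagents that add atoms: tert-butyldimethylsilyl triflate, CC(C)(C)[Si](C)(C)OS(=O)(=O)C(F)(F)F
Why: The nucleophilic diazo carbon attacks the silyl triflate and the hindered amine removes the proton (electrophilic C-silylation of a diazoacetate); the allylic ester and benzyl ether should tolerate the buffered, cold conditions.

**Step 5**
Reactants: 7 the silyl diazoacetate
Product: 8 (2S,3E)-5-[4-(benzyloxy)-3-methoxyphenyl]pent-3-en-2-yl 2-(tert-butyldimethylsilyl)-2-oxoacetate (allylic silyl glyoxylate)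
Conditions: dimethyldioxirane (1.1 equiv, acetone solution), CH2Cl2, −78 → −20 °C, dark
Reagents that add atoms: dimethyldioxirane, CC1(C)OO1
Why: Oxygen-atom transfer from the electrophilic dioxirane to the nucleophilic diazo carbon with loss of N2 gives the acylsilane (dioxirane oxidation of a silyl diazoacetate); with one equivalent at low temperature the trans alkene, deactivated by the allylic ester oxygen, and the arenes should not compete.

**Step 6**
Reactants: 9 4-(benzyloxy)-3-methoxybenzyl alcohol
Product: 10 4-(benzyloxy)-3-methoxybenzyl chloride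
Conditions: SOCl2, CH2Cl2, 0 °C
Reagents that add atoms: thionyl chloride, ClS(Cl)=O
Why: Chlorodehydroxylation of the electron-rich benzylic alcohol through its chlorosulfite is fast at 0 °C, and the benzyl aryl ether tolerates the brief exposure to HCl.

**Step 7**
Reactants: 10 4-(benzyloxy)-3-methoxybenzyl chloride
Product: 11 [4-(benzyloxy)-3-methoxybenzyl]magnesium chloride (THF solution, titrated, used directly)
Conditions: Mg turnings (I2-activated), THF, 0 °C, slow addition, ca. 0.2 M
Reagents that add atoms: magnesium, [Mg]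
Why: Insertion of magnesium into the benzylic C–Cl bond (Grignard formation); low temperature, dilution and slow addition hold back Wurtz homocoupling, and any bibenzyl formed is inert in step 8.

**Step 8**
Reactants: 8 the allylic silyl glyoxylate; 11 [4-(benzyloxy)-3-methoxybenzyl]magnesium chloride
Product: 16 (2S,3R,4E)-2,3-bis[4-(benzyloxy)-3-methoxybenzyl]-2-[(tert-butyldimethylsilyl)oxy]hex-4-enoic acid, via magnesium alkoxide adduct 12 (not isolated), via magnesium enolate 13 (not isolated), via silyl ketene acetal 14 (not isolated), via trimethylsilyl ester 15 (not isolated)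
Conditions: 11 (1.3 equiv), THF, −78 °C, slow addition of 8; then Me3SiCl/Et3N (3 equiv each), −78 °C → rt, then 40 °C; 1 M HCl work-up
Reagents that add atoms: none
Why: Proposed new method: the benzylic Grignard should attack the acylsilane carbonyl of 8 (a ketone activated by the adjacent ester and far more electrophilic than the ester) to give the magnesium-bridged α-silyl alkoxide 12, whose [1,2]-Brook shift (carbon-to-oxygen silyl migration, driven by the ester-stabilised carbanion) releases glycolate enolate 13 with the silyloxy group cis to the enolate oxygen; O-silylation to 14 and warming then trigger the Ireland–Claisen [3,3] shift that makes the C3–C4 bond. The closest known reaction types are the nucleophile addition/Brook three-component couplings of silyl glyoxylates and the Ireland–Claisen rearrangement of α-silyloxy allyl ester enolates with 1,3-chirality transfer, and what is untested is their fusion with a benzylic Grignard reagent and a chiral secondary allylic ester in one flask. No ring is closed, the only cyclic array being the six-membered chair transition state. In that chair the Z ketene acetal places the silyloxy group equatorial and its arylmethyl group axial (setting acid C2 as S), and the E alkene places the second arylmethyl group equatorial (setting acid C3 as R), which puts the two arylmethyl groups cis on the later lactone. The absolute sense is set by the S carbinol carbon, whose methyl group takes the equatorial position and so decides which alkene face bonds, its chirality being traded for the E-propenyl group. The step needs ketone-over-ester chemoselectivity, a clean Brook shift before the enolate meets more glyoxylate, and a single enolate geometry, which are secured by the acylsilane's electrophilicity, by slow addition of 8 to excess 11 at −78 °C and by the magnesium bridge in 12.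

**Step 9**
Reactants: 16 the hexenoic acid
Product: 19 (3S,4R)-3,4-bis[4-(benzyloxy)-3-methoxybenzyl]-3-[(tert-butyldimethylsilyl)oxy]dihydrofuran-2(3H)-one, via aldehyde acid 17 (not isolated), via hydroxy acid 18 (not isolated)
Conditions: O3, CH2Cl2/MeOH, −78 °C (Sudan Red 7B end-point); NaBH4, −78 → 0 °C; 1 M HCl; TsOH (cat.), CH2Cl2, rt
Reagents that add atoms: ozone, [O-][O+]=O
Why: Ozonolysis of the propenyl alkene (far more reactive than the benzyl-protected guaiacyl rings at −78 °C) with in situ hydride reduction gives the γ-hydroxy acid, which closes to the γ-lactone on acidification (intramolecular esterification favoured by the quaternary α-carbon); C3 and C4 are not touched, and reducing the aldehyde cold as it forms should avoid epimerisation at C4.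

**Step 10**
Reactants: 19 the silyloxy lactone
Product: 20 (3S,4R)-3,4-bis[4-(benzyloxy)-3-methoxybenzyl]-3-hydroxydihydrofuran-2(3H)-one
Conditions: HF·pyridine, THF, 0 °C → rt
Reagents that add atoms: none
Why: Fluoride-driven cleavage of the tertiary silyl ether (Si–F bond formation); the lactone, the benzyl ethers and both stereocentres should be unaffected under acidic fluoride conditions.

**Step 11**
Reactants: 20 the dibenzyl hydroxy lactone
Product: 21 (3S,4R)-3-hydroxy-3,4-bis(4-hydroxy-3-methoxybenzyl)dihydrofuran-2(3H)-one (target)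
Conditions: H2 (1 atm), 10% Pd/C, EtOAc/EtOH, rt
Reagents that add atoms: none
Why: Heterogeneous hydrogenolysis of the two benzyl aryl ethers; the lactone C–O bonds and the tertiary alcohol are not benzylic, so only the O–CH2Ph bonds are cleaved and the stereocentres persist.

**Compound list**

1 | eugenol | COc1cc(CC=C)ccc1O | starting material
2 | 4-allyl-1-(benzyloxy)-2-methoxybenzene | COc1cc(CC=C)ccc1OCc1ccccc1 | intermediate
3 | (S)-but-3-en-2-ol | C[C@H](O)C=C | starting material
4 | (2S,3E)-5-[4-(benzyloxy)-3-methoxyphenyl]pent-3-en-2-ol | COc1cc(C/C=C/[C@H](C)O)ccc1OCc1ccccc1 | intermediate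
5 | (2S,3E)-5-[4-(benzyloxy)-3-methoxyphenyl]pent-3-en-2-yl 2-(2-tosylhydrazinylidene)acetate | COc1cc(C/C=C/[C@H](C)OC(=O)C=NNS(=O)(=O)c2ccc(C)cc2)ccc1OCc1ccccc1 | intermediate (not isolated)
6 | (2S,3E)-5-[4-(benzyloxy)-3-methoxyphenyl]pent-3-en-2-yl 2-diazoacetate | COc1cc(C/C=C/[C@H](C)OC(=O)C=[N+]=[N-])ccc1OCc1ccccc1 | intermediate
7 | (2S,3E)-5-[4-(benzyloxy)-3-methoxyphenyl]pent-3-en-2-yl 2-(tert-butyldimethylsilyl)-2-diazoacetate | COc1cc(C/C=C/[C@H](C)OC(=O)C(=[N+]=[N-])[Si](C)(C)C(C)(C)C)ccc1OCc1ccccc1 | intermediate
8 | (2S,3E)-5-[4-(benzyloxy)-3-methoxyphenyl]pent-3-en-2-yl 2-(tert-butyldimethylsilyl)-2-oxoacetate | COc1cc(C/C=C/[C@H](C)OC(=O)C(=O)[Si](C)(C)C(C)(C)C)ccc1OCc1ccccc1 | intermediate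
9 | 4-(benzyloxy)-3-methoxybenzyl alcohol | COc1cc(CO)ccc1OCc1ccccc1 | starting material
10 | 4-(benzyloxy)-3-methoxybenzyl chloride | COc1cc(CCl)ccc1OCc1ccccc1 | intermediate
11 | [4-(benzyloxy)-3-methoxybenzyl]magnesium chloride | COc1cc(C[Mg]Cl)ccc1OCc1ccccc1 | intermediate (solution, used directly)
12 | chloromagnesium alkoxide of (2S,3E)-5-[4-(benzyloxy)-3-methoxyphenyl]pent-3-en-2-yl 3-[4-(benzyloxy)-3-methoxyphenyl]-2-(tert-butyldimethylsilyl)-2-hydroxypropanoate, both epimers at the alkoxide carbon | COc1cc(C/C=C/[C@H](C)OC(=O)C(Cc2ccc(OCc3ccccc3)c(OC)c2)(O[Mg]Cl)[Si](C)(C)C(C)(C)C)ccc1OCc1ccccc1 | intermediate (not isolated)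
13 | chloromagnesium (Z)-enolate of (2S,3E)-5-[4-(benzyloxy)-3-methoxyphenyl]pent-3-en-2-yl 3-[4-(benzyloxy)-3-methoxyphenyl]-2-[(tert-butyldimethylsilyl)oxy]propanoate, silyloxy cis to O–Mg | COc1cc(C/C=C/[C@H](C)O/C(O[Mg]Cl)=C(/O[Si](C)(C)C(C)(C)C)Cc2ccc(OCc3ccccc3)c(OC)c2)ccc1OCc1ccccc1 | intermediate (not isolated)
14 | (Z)-trimethylsilyl ketene acetal of the same ester, tert-butyldimethylsilyloxy cis to trimethylsilyloxy | COc1cc(C/C=C/[C@H](C)O/C(O[Si](C)(C)C)=C(/O[Si](C)(C)C(C)(C)C)Cc2ccc(OCc3ccccc3)c(OC)c2)ccc1OCc1ccccc1 | intermediate (not isolated)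
15 | trimethylsilyl (2S,3R,4E)-2,3-bis[4-(benzyloxy)-3-methoxybenzyl]-2-[(tert-butyldimethylsilyl)oxy]hex-4-enoate | COc1cc(C[C@@H]([C@@](O[Si](C)(C)C(C)(C)C)(Cc2ccc(OCc3ccccc3)c(OC)c2)C(=O)O[Si](C)(C)C)/C=C/C)ccc1OCc1ccccc1 | intermediate (not isolated)
16 | (2S,3R,4E)-2,3-bis[4-(benzyloxy)-3-methoxybenzyl]-2-[(tert-butyldimethylsilyl)oxy]hex-4-enoic acid | COc1cc(C[C@@H]([C@@](O[Si](C)(C)C(C)(C)C)(Cc2ccc(OCc3ccccc3)c(OC)c2)C(=O)O)/C=C/C)ccc1OCc1ccccc1 | intermediate
17 | (2S,3S)-2,3-bis[4-(benzyloxy)-3-methoxybenzyl]-2-[(tert-butyldimethylsilyl)oxy]-4-oxobutanoic acid | COc1cc(C[C@@H]([C@@](O[Si](C)(C)C(C)(C)C)(Cc2ccc(OCc3ccccc3)c(OC)c2)C(=O)O)C=O)ccc1OCc1ccccc1 | intermediate (not isolated)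
18 | (2S,3R)-2,3-bis[4-(benzyloxy)-3-methoxybenzyl]-2-[(tert-butyldimethylsilyl)oxy]-4-hydroxybutanoic acid | COc1cc(C[C@@H]([C@@](O[Si](C)(C)C(C)(C)C)(Cc2ccc(OCc3ccccc3)c(OC)c2)C(=O)O)CO)ccc1OCc1ccccc1 | intermediate (not isolated)
19 | (3S,4R)-3,4-bis[4-(benzyloxy)-3-methoxybenzyl]-3-[(tert-butyldimethylsilyl)oxy]dihydrofuran-2(3H)-one | COc1cc(C[C@@H]2COC(=O)[C@]2(O[Si](C)(C)C(C)(C)C)Cc2ccc(OCc3ccccc3)c(OC)c2)ccc1OCc1ccccc1 | intermediate
20 | (3S,4R)-3,4-bis[4-(benzyloxy)-3-methoxybenzyl]-3-hydroxydihydrofuran-2(3H)-one | COc1cc(C[C@@H]2COC(=O)[C@]2(O)Cc2ccc(OCc3ccccc3)c(OC)c2)ccc1OCc1ccccc1 | intermediate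
21 | (3S,4R)-3-hydroxy-3,4-bis(4-hydroxy-3-methoxybenzyl)dihydrofuran-2(3H)-one | COc1cc(C[C@@H]2COC(=O)[C@]2(O)Cc2ccc(O)c(OC)c2)ccc1O | target

**Step count and risks**

Total: 11 steps. Longest linear sequence: 9 steps (1, 2, 3, 4, 5, 8, 9, 10, 11); the Grignard branch (steps 6 and 7) joins at step 8.

Steps most likely to fail:

1. Step 8 (the step carrying the new-method label). The enolate may add to a second molecule of glyoxylate, O-silylation of the magnesium enolate may be incomplete, or the enolate geometry may erode and lower the diastereoselectivity of the [3,3] shift.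

2. Step 5. The dioxirane may also epoxidise the trans alkene or oxidise the electron-rich arene instead of reacting only at the diazo carbon. The fallback sets out from 3 and runs the same three operations on the butenol itself. Diazoacetylation passes through the tosylhydrazone ester (S)-but-3-en-2-yl 2-(2-tosylhydrazinylidene)acetate F1 to the diazoacetate (S)-but-3-en-2-yl 2-diazoacetate F2. C-silylation gives (S)-but-3-en-2-yl 2-(tert-butyldimethylsilyl)-2-diazoacetate F3. Its dioxirane oxidation to (S)-but-3-en-2-yl 2-(tert-butyldimethylsilyl)-2-oxoacetate F4 meets only a monosubstituted, ester-deactivated alkene and no arene. Cross-metathesis of F4 with 2 (second-generation Grubbs catalyst, benzoquinone, CH2Cl2, 40 °C, dark) then comes back at 8.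

3. Step 2. E selectivity may be incomplete and the double bond may migrate into conjugation with the arene during metathesis; either would erode the diastereoselectivity of step 8. The fallback sets out from 10 and purchased (S)-but-3-yn-2-ol (C[C@H](O)C#C). Palladium-catalysed coupling of the terminal alkyne with the benzylic chloride (PdCl2(MeCN)2, XPhos, Cs2CO3, THF, 65 °C) gives (S)-5-[4-(benzyloxy)-3-methoxyphenyl]pent-3-yn-2-ol F5. Hydroxyl-directed trans-hydroalumination with NaAlH2(OCH2CH2OMe)2 in THF at 0 °C and protonolysis should give the E-allylic alcohol only and comes back at 4.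

**Further compounds**

F1 | step 5 | (S)-but-3-en-2-yl 2-(2-tosylhydrazinylidene)acetate | C=C[C@H](C)OC(=O)C=NNS(=O)(=O)c1ccc(C)cc1
F2 | step 5 | (S)-but-3-en-2-yl 2-diazoacetate | C=C[C@H](C)OC(=O)C=[N+]=[N-]
F3 | step 5 | (S)-but-3-en-2-yl 2-(tert-butyldimethylsilyl)-2-diazoacetate | C=C[C@H](C)OC(=O)C(=[N+]=[N-])[Si](C)(C)C(C)(C)C
F4 | step 5 | (S)-but-3-en-2-yl 2-(tert-butyldimethylsilyl)-2-oxoacetate | C=C[C@H](C)OC(=O)C(=O)[Si](C)(C)C(C)(C)C
F5 | step 2 | (S)-5-[4-(benzyloxy)-3-methoxyphenyl]pent-3-yn-2-ol | COc1cc(CC#C[C@H](C)O)ccc1OCc1ccccc1
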